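A direct plan would take rings A and B ready-made from (+)-podocarpic acid A1, reduce its aromatic ring C to the enone A2, cut that ring open oxidatively to the triacid A3, and regrow the side chain by decarboxylative radical addition to the α-methylene-γ-butyrolactone A4, ending with a sulfoxide elimination from the sulfide A5.
Its weakest steps would be:
(a) the reduction, dehydrogenation and ozonolysis stretch that excises ring C: it builds an enone only to destroy it, discards ring carbons, leaves C12 as a carboxyl that is sacrificed one step later, and sets C8 only by a reversible protonation;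
(b) the one-pot anhydride formation, thiohydroxamate ester formation and radical addition on an unprotected triacid: telling three free acids apart rests on a reversible anhydride opening, and the light-driven chain must outrun simple decarboxylative rearrangement, on a substrate class where this is untested;
(c) the final sulfoxide elimination: it follows an unselective C13 centre, must take the ring hydrogen and not the chain hydrogen, and is run hot on the finished diacid.

**Retrosynthetic overview**
- The decalin is cut at C4–C5 and C9–C10, so that both rings close in one radical bicyclisation of an acyclic polyene. C4 and C8, the two ring carbons that carry carboxyl groups, are the two electrophilic radical positions of a polarity-alternating chain (C4 radical → C5=C10 → C10 radical → C9=C8–CO2Et).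
- Ring A closes first and ring B second. C4, C5, C9 and C10 are set together, their absolute sense by an 8-phenylmenthyl ester at the carbon that becomes C19; C8 is then equilibrated to its more stable configuration.
- The C3 carbonyl that creates the radical and steers C4 is removed with zinc. The auxiliary ester can only be cleaved by hydride, so C17 and C19 pass through the alcohol level once.
- The intact butenolide is joined at C12–C13 by B-alkyl Suzuki coupling of the C9 vinyl group with 3-bromofuran-2(5H)-one. No ring is excised, no carbon is discarded, and no elimination decides where the butenolide double bond lies.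

Key step: step 8

**Remarks on the chemistry**
- Labdane numbering is used for all cyclised compounds (C17 on C8, C18/C19 on C4, C20 on C10).
- Assumption: the (1R,2S,5R)-auxiliary is taken to shield the face of the C4 radical that leads to the 10β-methyl series, as in the related podocarpate ring system. If the opposite sense were found, the enantiomeric auxiliary would be used and nothing else changes.
- Diastereomers from incomplete auxiliary control should be separable at 15, where the auxiliary is still attached.

**Route**

Step 1
Reactants: 1 (−)-8-phenylmenthol [(1R,2S,5R)-5-methyl-2-(2-phenylpropan-2-yl)cyclohexan-1-ol]; 2 ethyl 2-methyl-3-oxobutanoate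
Product: 3 (−)-8-phenylmenthyl 2-methyl-3-oxobutanoate (both C2 epimers)
Conditions: DMAP (0.2 equiv), toluene, reflux, 4 Å sieves (removal of EtOH)
Reagents that add atoms: none
Why: DMAP-catalysed transesterification of a β-keto ester, driven by removal of ethanol, loads the auxiliary on the carbonyl that becomes C19; the C2 centre may stay a mixture because it becomes a radical centre.

Step 2
Reactants: 4 ethyl 2-(diphenoxyphosphoryl)acetate; 5 5-bromo-2-methylpent-2-ene
Product: 6 ethyl 2-(diphenoxyphosphoryl)-6-methylhept-5-enoate (racemic)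
Conditions: NaH (1.05 equiv), DMSO, rt; then 5, NaI (0.1 equiv), 50 °C
Reagents that add atoms: none
Why: SN2 C-alkylation of the doubly stabilised phosphonoacetate anion by the primary homoallylic bromide joins C8 to C7 and brings in C6, C5, C10 and both methyl groups on C10.

Step 3
Reactants: 6 ethyl 2-(diphenoxyphosphoryl)-6-methylhept-5-enoate; 7 acrolein
Product: 8 ethyl (2Z)-2-(4-methylpent-3-en-1-yl)penta-2,4-dienoate
Conditions: NaH (1.1 equiv), THF, −78 °C; then 7 (1.5 equiv), −78 → −20 °C
Reagents that add atoms: none
Why: Ando-type Horner–Wadsworth–Emmons olefination, in which the electron-poor diaryl phosphonate makes elimination from the first adduct fast and gives the kinetic (Z)-trisubstituted enoate, so the vinyl group (C11, C12) sits cis to the ester and trans to the chain as the closure of ring B requires.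

Step 4
Reactants: 8 ethyl (2Z)-2-(4-methylpent-3-en-1-yl)penta-2,4-dienoate
Product: 9 ethyl (2Z)-2-[(3E)-5-hydroxy-4-methylpent-3-en-1-yl]penta-2,4-dienoate
Conditions: SeO2 (0.3 equiv), t-BuOOH (70% aq, 3 equiv), salicylic acid (0.1 equiv), CH2Cl2, 0 °C → rt
Reagents that add atoms: selenium dioxide, O=[Se]=O (delivers the oxygen and is regenerated by tert-butyl hydroperoxide, CC(C)(C)OO)
Why: Selenium dioxide allylic oxidation (ene reaction, then [2,3]-sigmatropic shift) attacks the electron-rich trisubstituted alkene and not the dienoate, and selects its (E)-methyl group, the future C1.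

Step 5
Reactants: 9 ethyl (2Z)-2-[(3E)-5-hydroxy-4-methylpent-3-en-1-yl]penta-2,4-dienoate
Product: 10 ethyl (2Z)-2-[(3E)-5-bromo-4-methylpent-3-en-1-yl]penta-2,4-dienoate
Conditions: CBr4 (1.2 equiv), PPh3 (1.25 equiv), CH2Cl2, −20 → 0 °C
Reagents that add atoms: carbon tetrabromide, BrC(Br)(Br)Br
Why: Appel bromination of the primary allylic alcohol, an SN2 displacement of the alkoxyphosphonium ion that leaves the (E)-alkene in place.

Step 6
Reactants: 3 (−)-8-phenylmenthyl 2-methyl-3-oxobutanoate; 10 ethyl (2Z)-2-[(3E)-5-bromo-4-methylpent-3-en-1-yl]penta-2,4-dienoate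
Product: 11 (−)-8-phenylmenthyl (6E,10Z)-10-(ethoxycarbonyl)-2,6-dimethyl-3-oxotrideca-6,10,12-trienoate (C2 epimers)
Conditions: 3 (1.1 equiv), NaH (1.2 equiv), THF, 0 °C; n-BuLi (1.15 equiv), −10 °C; then 10, −78 → 0 °C; aq NH4Cl
Reagents that add atoms: none
Why: Alkylation of the acetoacetate dianion at its more basic terminal carbon (the future C2) by the allylic bromide forms C1–C2 and at −78 °C should be far faster than addition to the hindered dienoate.

Step 7
Reactants: 11 (−)-8-phenylmenthyl (6E,10Z)-10-(ethoxycarbonyl)-2,6-dimethyl-3-oxotrideca-6,10,12-trienoate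
Product: 12 (−)-8-phenylmenthyl (6E,10Z)-2-bromo-10-(ethoxycarbonyl)-2,6-dimethyl-3-oxotrideca-6,10,12-trienoate (C2 epimers)
Conditions: NBS (1.05 equiv), Mg(ClO4)2 (0.3 equiv), EtOAc, 0 °C, dark
Reagents that add atoms: N-bromosuccinimide, O=C1CCC(=O)N1Br
Why: Magnesium-chelate-promoted enolisation and electrophilic bromination of the 1,3-dicarbonyl unit, much faster than reaction of NBS with the alkenes, gives the tertiary bromide that serves as radical precursor and as bromine donor.

Step 8
Reactants: 12 (−)-8-phenylmenthyl (6E,10Z)-2-bromo-10-(ethoxycarbonyl)-2,6-dimethyl-3-oxotrideca-6,10,12-trienoate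
Product: 13 17-ethyl 19-[(−)-8-phenylmenthyl] 8-bromo-3-oxo-13,14,15,16-tetranorlabd-11-ene-17,19-dioate (trans-decalin with 5α-H, 9α-H, 10β-CH3, axial 4β ester, 9β-vinyl; both C8 epimers)
Conditions: Et3B (1 M in hexane, 0.3 equiv in three portions), air (syringe), toluene (0.01 M), 0 °C → rt; no Lewis acid
Reagents that add atoms: none
Why: Et3B/O2 starts a bromine-atom-transfer chain in which the electrophilic tertiary 1,3-dicarbonyl radical at C4 adds 6-endo-trig to C5 of the electron-rich C5=C10 alkene and closes ring A, the nucleophilic tertiary C10 radical adds 6-endo-trig to C9, the β-carbon of the dienoate, and closes ring B, and the electrophilic C8 radical takes bromine from a further molecule of 12. The closest known reactions are the atom-transfer tandem cyclisations of unsaturated α-bromo β-keto esters and the trivalent-manganese oxidative bicyclisation of 2-methylacetoacetates of 8-phenylmenthol that gives the podocarpate ring system. For C4, the free radical reacts through the conformer with the keto and ester dipoles opposed, which puts the ester (C19) axial and cis to C20; for C5 and C10, a chair-like transition state on the (E)-alkene gives the trans ring fusion; for C9, the (Z)-dienoate holds the vinyl group trans to C7 and hence equatorial (9α-H); the absolute sense comes from the phenyl ring of the auxiliary, which stacks over one face of the planar dicarbonyl radical so that the alkene attacks the other. The step needs 6-endo over 5-exo closure in ring A (secured by the ring carbonyl and the methyl group on C10), closure of ring B before bromine transfer to C10 (secured by working at 0.01 M), and attack at C9 and not at C12 of the diene (the latter would need an 8-membered ring). The two C8 bromide epimers are of no consequence because C8 is reset in step 9.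

Step 9
Reactants: 13 17-ethyl 19-[(−)-8-phenylmenthyl] 8-bromo-3-oxo-13,14,15,16-tetranorlabd-11-ene-17,19-dioate
Product: 15 17-ethyl 19-[(−)-8-phenylmenthyl] (8βH)-13,14,15,16-tetranorlabd-11-ene-17,19-dioate (C17 ester equatorial), via C8-epimeric debrominated deoxo diester 14 (not isolated)
Conditions: Zn dust (activated, 25 equiv), HCl (g)-saturated Et2O, −10 → 0 °C; filter, concentrate; then NaOEt (0.3 equiv), EtOH, 78 °C; chromatography
Reagents that add atoms: none
Why: Zinc reduces the tertiary α-bromo ester (through its zinc enolate) and the C3 ketone (Clemmensen reduction, anhydrous variant that spares esters), and ethoxide then equilibrates the enolisable C8 centre to the isomer with the C17 ester equatorial and trans to the C9 vinyl group (8β-H), the exchange at C17 being degenerate and the quaternary C4 ester inert.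

Step 10
Reactants: 15 17-ethyl 19-[(−)-8-phenylmenthyl] (8βH)-13,14,15,16-tetranorlabd-11-ene-17,19-dioate
Product: 16 (8βH)-13,14,15,16-tetranorlabd-11-ene-17,19-diol
Conditions: LiAlH4 (4 equiv), THF, 0 °C → reflux; H2O/NaOH work-up; auxiliary 1 recovered
Reagents that add atoms: none
Why: Hydride reduction cleaves both esters, which is the practical way to release the neopentyl axial C19 acyl group from its hindered secondary alkyl ester, and it touches no stereocentre.

Step 11
Reactants: 16 (8βH)-13,14,15,16-tetranorlabd-11-ene-17,19-diol; 17 3-bromofuran-2(5H)-one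
Product: 19 (8βH)-17,19-dihydroxylabd-13-en-16,15-olide, via tris(9-borabicyclononyl) adduct 18 (not isolated)
Conditions: 9-BBN (0.5 M in THF, 3.5 equiv), 0 °C → rt; then 17 (1.5 equiv), PdCl2(dppf) ([1,1'-bis(diphenylphosphino)ferrocene]dichloropalladium, divalent palladium, 5 mol%), AsPh3 (10 mol%), Cs2CO3 (3 equiv), DMF/H2O, rt
Reagents that add atoms: none
Why: Anti-Markovnikov hydroboration of the monosubstituted alkene with 9-BBN followed by B-alkyl Suzuki–Miyaura coupling with the alkenyl bromide (retention at the sp2 carbon) forms C12–C13 and brings in the butenolide with its double bond already in place; the borinate esters formed at the two hydroxyls are hydrolysed on work-up.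

Step 12
Reactants: 19 (8βH)-17,19-dihydroxylabd-13-en-16,15-olide
Product: 20 (8βH)-labd-13-en-16,15-olide-17,19-dioic acid (target)
Conditions: CrO3/H2SO4/H2O (Jones reagent, hexavalent chromium), acetone, 0 °C → rt; i-PrOH quench
Reagents that add atoms: water, O
Why: Jones oxidation takes both primary alcohols through the aldehyde hydrates to the carboxylic acids without touching the butenolide, and C8 stays in its more stable configuration with the carboxyl equatorial.

**Compound list**
1 | (−)-8-phenylmenthol, (1R,2S,5R)-5-methyl-2-(2-phenylpropan-2-yl)cyclohexan-1-ol | CC(C)(c1ccccc1)[C@@H]1CC[C@@H](C)C[C@H]1O | starting material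
2 | ethyl 2-methyl-3-oxobutanoate | CCOC(=O)C(C)C(C)=O | starting material
3 | (−)-8-phenylmenthyl 2-methyl-3-oxobutanoate (C2 epimers) | CC(=O)C(C)C(=O)O[C@@H]1C[C@H](C)CC[C@H]1C(C)(C)c1ccccc1 | intermediate
4 | ethyl 2-(diphenoxyphosphoryl)acetate | CCOC(=O)CP(=O)(Oc1ccccc1)Oc1ccccc1 | starting material
5 | 5-bromo-2-methylpent-2-ene | CC(C)=CCCBr | starting material
6 | ethyl 2-(diphenoxyphosphoryl)-6-methylhept-5-enoate (racemic) | CCOC(=O)C(CCC=C(C)C)P(=O)(Oc1ccccc1)Oc1ccccc1 | intermediate
7 | acrolein | C=CC=O | starting material
8 | ethyl (2Z)-2-(4-methylpent-3-en-1-yl)penta-2,4-dienoate | C=C/C=C(\C(=O)OCC)CCC=C(C)C | intermediate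
9 | ethyl (2Z)-2-[(3E)-5-hydroxy-4-methylpent-3-en-1-yl]penta-2,4-dienoate | C=C/C=C(\C(=O)OCC)CC/C=C(\C)CO | intermediate
10 | ethyl (2Z)-2-[(3E)-5-bromo-4-methylpent-3-en-1-yl]penta-2,4-dienoate | C=C/C=C(\C(=O)OCC)CC/C=C(\C)CBr | intermediate
11 | (−)-8-phenylmenthyl (6E,10Z)-10-(ethoxycarbonyl)-2,6-dimethyl-3-oxotrideca-6,10,12-trienoate (C2 epimers) | C=C/C=C(\C(=O)OCC)CC/C=C(\C)CCC(=O)C(C)C(=O)O[C@@H]1C[C@H](C)CC[C@H]1C(C)(C)c1ccccc1 | intermediate
12 | (−)-8-phenylmenthyl (6E,10Z)-2-bromo-10-(ethoxycarbonyl)-2,6-dimethyl-3-oxotrideca-6,10,12-trienoate (C2 epimers) | C=C/C=C(\C(=O)OCC)CC/C=C(\C)CCC(=O)C(C)(Br)C(=O)O[C@@H]1C[C@H](C)CC[C@H]1C(C)(C)c1ccccc1 | intermediate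
13 | 17-ethyl 19-[(−)-8-phenylmenthyl] 8-bromo-3-oxo-13,14,15,16-tetranorlabd-11-ene-17,19-dioate (C8 epimers) | C[C@]12CCC(=O)[C@](C)(C(=O)O[C@@H]3C[C@H](C)CC[C@H]3C(C)(C)c3ccccc3)[C@@H]1CCC(Br)(C(=O)OCC)[C@@H]2C=C | intermediate
14 | 17-ethyl 19-[(−)-8-phenylmenthyl] 13,14,15,16-tetranorlabd-11-ene-17,19-dioate (C8 epimers) | C[C@]12CCC[C@](C)(C(=O)O[C@@H]3C[C@H](C)CC[C@H]3C(C)(C)c3ccccc3)[C@@H]1CCC(C(=O)OCC)[C@@H]2C=C | intermediate
15 | 17-ethyl 19-[(−)-8-phenylmenthyl] (8βH)-13,14,15,16-tetranorlabd-11-ene-17,19-dioate | C[C@]12CCC[C@](C)(C(=O)O[C@@H]3C[C@H](C)CC[C@H]3C(C)(C)c3ccccc3)[C@@H]1CC[C@@H](C(=O)OCC)[C@@H]2C=C | intermediate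
16 | (8βH)-13,14,15,16-tetranorlabd-11-ene-17,19-diol | C[C@]12CCC[C@](C)(CO)[C@@H]1CC[C@@H](CO)[C@@H]2C=C | intermediate
17 | 3-bromofuran-2(5H)-one | O=C1OCC=C1Br | starting material
18 | 12-(9-borabicyclo[3.3.1]nonan-9-yl) adduct of 16 with both hydroxyls as 9-BBN borinates | C[C@]12CCC[C@](C)(COB3C4CCCC3CCC4)[C@@H]1CC[C@@H](COB3C4CCCC3CCC4)[C@@H]2CCB3C4CCCC3CCC4 | intermediate
19 | (8βH)-17,19-dihydroxylabd-13-en-16,15-olide | C[C@]12CCC[C@](C)(CO)[C@@H]1CC[C@@H](CO)[C@@H]2CCC1=CCOC1=O | intermediate
20 | (8βH)-labd-13-en-16,15-olide-17,19-dioic acid | C[C@]12CCC[C@](C)(C(=O)O)[C@@H]1CC[C@@H](C(=O)O)[C@@H]2CCC1=CCOC1=O | target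

**Step count**
Total: 12 steps. Longest linear sequence: 11 steps (steps 2 to 12).

**Steps most likely to fail**

Step 8. The chain may stall after ring A, because bromine transfer to the C10 radical competes with its addition to the dienoate, or initiation may be inefficient. The fallback sets out from 11 and makes the same C4 radical by one-electron oxidation of its enolate with Mn(OAc)3·2H2O (trivalent manganese, 2.2 equiv) in degassed AcOH/EtOH at rt, without any halogen donor. The C10 radical can then only cyclise, and the final C8 radical is reduced by hydrogen abstraction from ethanol. This should give the 3-oxo diester F1 (C8 epimers), which under the conditions of step 9 (Zn, HCl; then NaOEt) comes back to the route at 15.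

Step 11. The base-labile bromobutenolide may decompose faster than it couples, and transmetalation from a borane that also carries two borinate esters may be slow. The fallback sets out from 16, hydroborates as before, and couples the borane under the same palladium catalysis with the acyclic, base-stable partner ethyl (E)-2-bromo-4-[(tert-butyldimethylsilyl)oxy]but-2-enoate (CCOC(=O)/C(Br)=C\CO[Si](C)(C)C(C)(C)C). This should give the (Z)-enoate F2. TsOH in MeOH then removes the silyl ether, and the freed hydroxyl closes the lactone onto the cis ester. The route is rejoined at 19.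

Step 3. Z selectivity may erode, or the phosphonate anion may add to acrolein in conjugate fashion; the E isomer would end as the C9 epimer. The fallback sets out from 5, which zinc dust and LiCl in THF convert into the organozinc bromide F3. Coupling with 3-iodo-5,6-dihydro-2H-pyran-2-one (PdCl2(dppf), divalent palladium) should give the lactone F4, in which the ring fixes the cis relation between the carboxyl and the future vinyl group. t-BuOK in THF opens F4 by 1,4-elimination to the (2Z)-dienoic acid F5, and EtI/K2CO3 in DMF esterifies it. The route is rejoined at 8.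

**Further compounds**
F1 | step 8 | 17-ethyl 19-[(−)-8-phenylmenthyl] 3-oxo-13,14,15,16-tetranorlabd-11-ene-17,19-dioate (C8 epimers) | C[C@]12CCC(=O)[C@](C)(C(=O)O[C@@H]3C[C@H](C)CC[C@H]3C(C)(C)c3ccccc3)[C@@H]1CCC(C(=O)OCC)[C@@H]2C=C
F2 | step 11 | ethyl (13Z)-15-[(tert-butyldimethylsilyl)oxy]-17,19-dihydroxy-(8βH)-labd-13-en-16-oate | C[C@]12CCC[C@](C)(CO)[C@@H]1CC[C@@H](CO)[C@@H]2CC/C(C(=O)OCC)=C/CO[Si](C)(C)C(C)(C)C
F3 | step 3 | (4-methylpent-3-en-1-yl)zinc bromide | CC(C)=CCC[Zn]Br
F4 | step 3 | 3-(4-methylpent-3-en-1-yl)-5,6-dihydro-2H-pyran-2-one | O=C1OCCC=C1CCC=C(C)C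
F5 | step 3 | (2Z)-2-(4-methylpent-3-en-1-yl)penta-2,4-dienoic acid | C=C/C=C(\C(=O)O)CCC=C(C)C
A1 | direct plan | (+)-podocarpic acid | C[C@]12CCC[C@](C)(C(=O)O)[C@@H]1CCc1ccc(O)cc12
A2 | direct plan | 12-oxopodocarp-13-en-19-oic acid (8β-H, 9α-H) | C[C@]12CCC[C@](C)(C(=O)O)[C@@H]1CC[C@H]3C=CC(=O)C[C@H]23
A3 | direct plan | (8βH)-13,14,15,16-tetranorlabdane-12,17,19-trioic acid | C[C@]12CCC[C@](C)(C(=O)O)[C@@H]1CC[C@@H](C(=O)O)[C@@H]2CC(=O)O
A4 | direct plan | α-methylene-γ-butyrolactone | C=C1CCOC1=O
A5 | direct plan | 13-(pyridin-2-ylsulfanyl)labdan-16,15-olide-17,19-dioic acid (C13 epimers) | C[C@]12CCC[C@](C)(C(=O)O)[C@@H]1CC[C@@H](C(=O)O)[C@@H]2CCC1(Sc2ccccn2)CCOC1=O
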